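**Retrosynthetic overview**

1. The left oxepene is opened at O–C23: the C18 allylic alcohol closes onto a (22S)-22,23-epoxide (7-endo); the C18 carbinol comes from reduction of a (Z)-19(20)-enone.
2. The left carbocycle C14–C15–C16–C17–C18–C19 is traced back to the cyclopentanone C14–C15–C16–C17–C18. C19 (from CH2Br2) is inserted between C18 and C14 by a β-oxido carbenoid 1,2-shift, and the enolate so formed is joined at once to the C20–C23 aldehyde, which completes the C30 skeleton.
3. The enabling feature is the quaternary C14 next to the oxygen-bearing C18 in that ring: as the more substituted α-carbon it is the one that migrates, and the enolate C18(O)=C19 is formed only at the inserted, otherwise inaccessible neopentyl carbon.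
4. The C15/C14 pair is set on the five-membered ring: catalytic asymmetric conjugate methylation (C15), then enolate methylation anti to it (C14, relay).
5. The right half comes from (2E,6E)-farnesyl acetate by a biomimetic epoxonium cascade and is joined to 2-iodocyclopentenone by B-alkyl Suzuki coupling. Ring order: right oxepane, right cyclohexane (one cascade), cyclopentenone (bought), left cyclohexanone (ring expansion), left oxepene.

Key step: step 10

Remark (numbering and abbreviations): squalene-type numbering is used (right half C2–C11 with O between C2 and C7, linker C12–C13, left half C14–C23 with O between C18 and C23); "ent-Shi ketone" is the L-fructose-derived enantiomer of the usual epoxidation ketone and is assumed to be purchasable; R1 = (3S,5aS,6S,7S,9aS)-3-(tert-butyldimethylsilyloxy)-2,2,5a,7-tetramethyl-7-(triethylsilyloxy)decahydro-1-benzoxepin-6-yl, R2 = the corresponding 3,7-diol, R3 = (5aS,6S,7S,9aS)-7-hydroxy-2,2,5a,7-tetramethyl-3-oxodecahydro-1-benzoxepin-6-yl.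

**Step 1**
Reactants: 1 (2E,6E)-farnesyl acetate
Product: 2 (2E)-5-[(2S,3S)-3-{2-[(2S)-3,3-dimethyloxiran-2-yl]ethyl}-3-methyloxiran-2-yl]-3-methylpent-2-en-1-yl acetate
Conditions: ent-Shi ketone (0.6 equiv), Oxone, K2CO3, Bu4NHSO4, borate/EDTA buffer, MeCN–DMM–H2O, 0 °C
Reagents that add atoms: Oxone (potassium peroxymonosulfate), [K+].[O-]S(=O)(=O)OO
Why: Shi asymmetric epoxidation should oxidise the two electron-rich trisubstituted olefins under reagent control (6S,7S and 3S), while the olefin next to the allylic acetate is deactivated and should stay.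

**Step 2**
Reactants: 2 bis-epoxide
Product: 4 [(3S,5aS,6R,7S,9aS)-3-(tert-butyldimethylsilyloxy)-7-hydroxy-2,2,5a,7-tetramethyldecahydro-1-benzoxepin-6-yl]methyl acetate, via acetoxonium triflate 3 (not isolated)
Conditions: TBSOTf, 2,6-di-tert-butyl-4-methylpyridine, CH2Cl2, −78 °C; then aq. NaHCO3, rt
Reagents that add atoms: tert-butyldimethylsilyl triflate, CC(C)(C)[Si](C)(C)OS(=O)(=O)C(F)(F)F; water, O
Why: In this epoxonium-ion tandem oxa-/carbacyclisation the silylated terminal epoxide should be opened at C2 by the 6,7-epoxide oxygen, the C10=C11 olefin should then attack C6 with inversion through a chair, and the acetate carbonyl should capture the C10 cation anti (equatorial C–O) before hydrolysis to the primary acetate, so that C6, C10 and C11 are relayed from the epoxide.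

**Step 3**
Reactants: 4 hydroxy acetate
Product: 5 [(3S,5aS,6R,7S,9aS)-3-(tert-butyldimethylsilyloxy)-2,2,5a,7-tetramethyl-7-(triethylsilyloxy)decahydro-1-benzoxepin-6-yl]methyl acetate
Conditions: TESOTf, 2,6-lutidine, CH2Cl2, −78 → 0 °C
Reagents that add atoms: triethylsilyl triflate, CC[Si](CC)(CC)OS(=O)(=O)C(F)(F)F
Why: A silyl triflate with a hindered pyridine base should silylate the tertiary C10 alcohol without touching the acetate.

**Step 4**
Reactants: 5 silyl ether acetate
Product: 6 R1-methanol, [(3S,5aS,6R,7S,9aS)-configured 6-(hydroxymethyl) compound]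
Conditions: DIBAL-H, CH2Cl2, −78 °C; Rochelle salt work-up
Reagents that add atoms: none
Why: Reductive ester cleavage through an aluminium alkoxide should free the primary alcohol without the 1,5-silyl migration that a basic methanolysis could cause.

**Step 5**
Reactants: 6 primary alcohol
Product: 7 R1-carbaldehyde (3S,5aS,6S,7S,9aS)
Conditions: Dess–Martin periodinane, NaHCO3, CH2Cl2, 0 °C → rt
Reagents that add atoms: none
Why: Dess–Martin oxidation under buffered conditions should give the aldehyde, whose equatorial C11 configuration is also the thermodynamic one.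

**Step 6**
Reactants: 7 aldehyde
Product: 8 R1-ethene, (3S,5aS,6S,7S,9aS)-6-ethenyl compound
Conditions: Ph3PCH3Br, KHMDS, THF, 0 °C; then 7, −78 → 0 °C
Reagents that add atoms: methyltriphenylphosphonium bromide, C[P+](c1ccccc1)(c1ccccc1)c1ccccc1.[Br-]
Why: Wittig methylenation of the hindered, non-conjugated aldehyde should be faster than β-elimination of the silyloxy group and supplies C13.

**Step 7**
Reactants: 8 vinyl compound; 9 2-iodocyclopent-2-en-1-one
Product: 11 2-[2-(R1)ethyl]cyclopent-2-en-1-one, via B-alkyl-9-BBN 10 (not isolated)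
Conditions: 9-BBN-H dimer, THF, rt; then 9, Pd(dppf)Cl2 (cat.), Ph3As (cat.), Cs2CO3, DMF–THF–H2O, rt
Reagents that add atoms: none
Why: Anti-Markovnikov hydroboration of the vinyl group and B-alkyl Suzuki–Miyaura coupling with the α-iodoenone should form the C13–C14 bond.

**Step 8**
Reactants: 11 2-alkylcyclopentenone
Product: 13 (2S,3S)-2,3-dimethyl-2-[2-(R1)ethyl]cyclopentan-1-one, via magnesium enolate 12 (not isolated)
Conditions: MeMgBr, Cu(OTf)2 (cat.), chiral imidazolinium NHC precursor (cat., the enantiomer that gives 15S), Et2O, −30 °C; then MeI, DMPU, −30 °C → rt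
Reagents that add atoms: methylmagnesium bromide, C[Mg]Br; iodomethane, CI
Why: Copper-catalysed asymmetric conjugate addition to the α-substituted enone should set C15 under catalyst control, and the regiodefined magnesium enolate should be methylated anti to the new C15 methyl, which sets quaternary C14 by relay.

**Step 9**
Reactants: 14 4-methylpent-3-en-1-ol
Product: 15 4-methylpent-3-enal
Conditions: Dess–Martin periodinane, NaHCO3, CH2Cl2, 0 °C; used as a cold solution
Reagents that add atoms: none
Why: Buffered Dess–Martin oxidation should give the β,γ-unsaturated aldehyde without shifting the double bond into conjugation.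

**Step 10**
Reactants: 13 cyclopentanone; 15 4-methylpent-3-enal
Product: 19 (3S,4S)-2-(1-hydroxy-4-methylpent-3-en-1-yl)-3,4-dimethyl-3-[2-(R1)ethyl]cyclohexan-1-one (epimers at C19 and C20), via dibromomethyl alkoxide 16 (not isolated), via lithium carbenoid 17 (not isolated), via lithium enolate 18 (not isolated)
Conditions: CH2Br2, LiTMP, THF, −78 °C; n-BuLi, −95 → −78 °C, then 0 °C; 15, −78 °C; then H2O
Reagents that add atoms: dibromomethane, BrCBr
Why: Dibromomethyllithium, generated in the presence of the ketone, should add to C18=O to give alkoxide 16; bromine–lithium exchange then gives the β-oxido carbenoid 17, in which C14 shifts from C18 to the carbenoid carbon with loss of LiBr and with retention at C14, so that the ring-enlarged ketone is born as its lithium enolate 18, which adds to aldehyde 15. The closest known reaction type is the β-oxido carbenoid one-carbon ring enlargement of 2-substituted cycloalkanones, in which the more highly substituted α-carbon migrates and the enolate forms only at the inserted carbon. No ring is closed by a cyclisation: the six-membered carbocycle C14–C15–C16–C17–C18–C19 arises from the five-membered ring C14–C15–C16–C17–C18 by a 1,2-alkyl shift that inserts C19 between C18 and C14. The new stereocentres C19 and C20 form without control and are both erased in step 11, whereas C14 and C15 pass through unchanged. The step needs migration of C14 instead of C17 and C–C bond formation at the neopentyl carbon C19; the first is secured by the quaternary, electron-rich C14, the second because the enolate double bond can only lie between C18 and the inserted carbon.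

**Step 11**
Reactants: 19 aldol
Product: 21 (2Z,3S,4S)-3,4-dimethyl-2-(4-methylpent-3-en-1-ylidene)-3-[2-(R1)ethyl]cyclohexan-1-one, via mesylate 20 (not isolated)
Conditions: MsCl, Et3N, CH2Cl2, 0 °C → rt
Reagents that add atoms: none
Why: Mesylation and E1cB elimination should give the enone, and the Z isomer (C21 syn to C18=O) should be favoured because the other places C21 against quaternary C14 (allylic 1,3-strain).

**Step 12**
Reactants: 21 bis-silyl enone
Product: 22 (2Z,3S,4S)-3,4-dimethyl-2-(4-methylpent-3-en-1-ylidene)-3-[2-(R2)ethyl]cyclohexan-1-one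
Conditions: HF·pyridine, pyridine, THF, 0 °C → rt
Reagents that add atoms: none
Why: Buffered HF should cleave both silyl ethers without the γ-deprotonation of the enone that basic fluoride could cause.

**Step 13**
Reactants: 22 diol
Product: 23 (2Z,3S,4S)-3,4-dimethyl-2-(4-methylpent-3-en-1-ylidene)-3-[2-(R3)ethyl]cyclohexan-1-one
Conditions: Dess–Martin periodinane, NaHCO3, CH2Cl2, rt
Reagents that add atoms: none
Why: C3–OH is the only secondary alcohol at this stage (C10–OH is tertiary, C18 is still a ketone, C22 still an olefin), so Dess–Martin oxidation should install the C3 ketone without a selectivity problem.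

**Step 14**
Reactants: 23 diketone
Product: 24 (2Z,3S,4S)-2-{2-[(2S)-3,3-dimethyloxiran-2-yl]ethylidene}-3,4-dimethyl-3-[2-(R3)ethyl]cyclohexan-1-one
Conditions: ent-Shi ketone, Oxone, K2CO3, buffer (pH 10.5), MeCN–DMM–H2O, 0 °C
Reagents that add atoms: Oxone (potassium peroxymonosulfate), [K+].[O-]S(=O)(=O)OO
Why: Shi epoxidation should touch only the electron-rich C22=C23 olefin (the enone olefin is electron-poor) and set C22 (S) under reagent control.

**Step 15**
Reactants: 24 epoxy enone
Product: 25 (1S,2Z,3S,4S)-2-{2-[(2S)-3,3-dimethyloxiran-2-yl]ethylidene}-3,4-dimethyl-3-[2-(R3)ethyl]cyclohexan-1-ol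
Conditions: (R)-Me-CBS oxazaborolidine, catecholborane, toluene, −78 °C; then MeOH, aq. NaHCO3
Reagents that add atoms: none
Why: Corey–Bakshi–Shibata reduction with catecholborane at low temperature should reduce the enone carbonyl in preference to the hindered saturated C3 ketone and deliver hydride under reagent control (alkylidene flank as the large group) to give (18S).

**Step 16**
Reactants: 25 epoxy allylic alcohol
Product: 26 sodwanone S
Conditions: CSA (cat.), CH2Cl2, −40 → 0 °C
Reagents that add atoms: none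
Why: Acid-promoted 7-endo-tet opening of the trisubstituted epoxide at its tertiary carbon C23 (Markovnikov, directed by the geminal methyls) by the C18 hydroxyl should close the oxepene with retention at C18 and C22.

**Compound list**

1 | (2E,6E)-farnesyl acetate | CC(=O)OC/C=C(\C)CC/C=C(\C)CCC=C(C)C | starting material
2 | (6S,7S,10S)-6,7:10,11-diepoxyfarnesyl acetate (farnesyl numbering) | CC(=O)OC/C=C(\C)CC[C@@H]1O[C@@]1(C)CC[C@@H]2OC2(C)C | intermediate
3 | acetoxonium (2-methyl-1,3-dioxan-2-ylium) triflate bridging O–C10 and O–C12 | O1C[C@H]2[C@]3(C)CC[C@H](O[Si](C)(C)C(C)(C)C)C(C)(C)O[C@H]3CC[C@]2(C)[O+]=C1C.[O-]S(=O)(=O)C(F)(F)F | intermediate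
4 | bicyclic hydroxy acetate (3-OTBS, 10-OH, 12-OAc) | CC(=O)OC[C@H]1[C@]2(C)CC[C@H](O[Si](C)(C)C(C)(C)C)C(C)(C)O[C@H]2CC[C@]1(C)O | intermediate
5 | 10-O-triethylsilyl ether of 4 | CC(=O)OC[C@H]1[C@]2(C)CC[C@H](O[Si](C)(C)C(C)(C)C)C(C)(C)O[C@H]2CC[C@]1(C)O[Si](CC)(CC)CC | intermediate
6 | C12 primary alcohol | OC[C@H]1[C@]2(C)CC[C@H](O[Si](C)(C)C(C)(C)C)C(C)(C)O[C@H]2CC[C@]1(C)O[Si](CC)(CC)CC | intermediate
7 | C12 aldehyde | O=C[C@H]1[C@]2(C)CC[C@H](O[Si](C)(C)C(C)(C)C)C(C)(C)O[C@H]2CC[C@]1(C)O[Si](CC)(CC)CC | intermediate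
8 | C11 vinyl compound | C=C[C@H]1[C@]2(C)CC[C@H](O[Si](C)(C)C(C)(C)C)C(C)(C)O[C@H]2CC[C@]1(C)O[Si](CC)(CC)CC | intermediate
9 | 2-iodocyclopent-2-en-1-one | O=C1CCC=C1I | starting material
10 | B-[2-(R1)ethyl]-9-borabicyclo[3.3.1]nonane | C1CCC2CCCC1B2CC[C@H]3[C@]4(C)CC[C@H](O[Si](C)(C)C(C)(C)C)C(C)(C)O[C@H]4CC[C@]3(C)O[Si](CC)(CC)CC | intermediate
11 | 2-[2-(R1)ethyl]cyclopent-2-en-1-one | O=C1CCC=C1CC[C@H]2[C@]3(C)CC[C@H](O[Si](C)(C)C(C)(C)C)C(C)(C)O[C@H]3CC[C@]2(C)O[Si](CC)(CC)CC | intermediate
12 | bromomagnesium enolate of the (15S) conjugate adduct | C[C@H]1CCC(O[Mg]Br)=C1CC[C@H]2[C@]3(C)CC[C@H](O[Si](C)(C)C(C)(C)C)C(C)(C)O[C@H]3CC[C@]2(C)O[Si](CC)(CC)CC | intermediate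
13 | (2S,3S)-2,3-dimethyl-2-[2-(R1)ethyl]cyclopentan-1-one | C[C@H]1CCC(=O)[C@@]1(C)CC[C@H]2[C@]3(C)CC[C@H](O[Si](C)(C)C(C)(C)C)C(C)(C)O[C@H]3CC[C@]2(C)O[Si](CC)(CC)CC | intermediate
14 | 4-methylpent-3-en-1-ol | CC(C)=CCCO | starting material
15 | 4-methylpent-3-enal | CC(C)=CCC=O | intermediate
16 | lithium 1-(dibromomethyl)cyclopentanolate (C18 epimers, centre later destroyed) | C[C@H]1CCC(O[Li])(C(Br)Br)[C@@]1(C)CC[C@H]2[C@]3(C)CC[C@H](O[Si](C)(C)C(C)(C)C)C(C)(C)O[C@H]3CC[C@]2(C)O[Si](CC)(CC)CC | intermediate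
17 | β-oxido carbenoid (α-bromo-α-lithio alkoxide) | C[C@H]1CCC(O[Li])(C([Li])Br)[C@@]1(C)CC[C@H]2[C@]3(C)CC[C@H](O[Si](C)(C)C(C)(C)C)C(C)(C)O[C@H]3CC[C@]2(C)O[Si](CC)(CC)CC | intermediate
18 | lithium enolate of the ring-enlarged ketone (C18–OLi, C18=C19) | C[C@H]1CCC(O[Li])=C[C@@]1(C)CC[C@H]2[C@]3(C)CC[C@H](O[Si](C)(C)C(C)(C)C)C(C)(C)O[C@H]3CC[C@]2(C)O[Si](CC)(CC)CC | intermediate
19 | aldol (3S,4S; epimers at C19 and C20) | C[C@H]1CCC(=O)C(C(O)CC=C(C)C)[C@@]1(C)CC[C@H]2[C@]3(C)CC[C@H](O[Si](C)(C)C(C)(C)C)C(C)(C)O[C@H]3CC[C@]2(C)O[Si](CC)(CC)CC | intermediate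
20 | C20 mesylate of 19 | C[C@H]1CCC(=O)C(C(OS(C)(=O)=O)CC=C(C)C)[C@@]1(C)CC[C@H]2[C@]3(C)CC[C@H](O[Si](C)(C)C(C)(C)C)C(C)(C)O[C@H]3CC[C@]2(C)O[Si](CC)(CC)CC | intermediate
21 | (Z)-enone, bis-silyl ether | C[C@H]1CCC(=O)/C(=C\CC=C(C)C)[C@@]1(C)CC[C@H]2[C@]3(C)CC[C@H](O[Si](C)(C)C(C)(C)C)C(C)(C)O[C@H]3CC[C@]2(C)O[Si](CC)(CC)CC | intermediate
22 | (Z)-enone 3,10-diol | C[C@H]1CCC(=O)/C(=C\CC=C(C)C)[C@@]1(C)CC[C@H]2[C@]3(C)CC[C@H](O)C(C)(C)O[C@H]3CC[C@]2(C)O | intermediate
23 | (Z)-enone 3-ketone | C[C@H]1CCC(=O)/C(=C\CC=C(C)C)[C@@]1(C)CC[C@H]2[C@]3(C)CCC(=O)C(C)(C)O[C@H]3CC[C@]2(C)O | intermediate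
24 | (22S)-22,23-epoxy enone | C[C@H]1CCC(=O)/C(=C\C[C@@H]4OC4(C)C)[C@@]1(C)CC[C@H]2[C@]3(C)CCC(=O)C(C)(C)O[C@H]3CC[C@]2(C)O | intermediate
25 | (18S)-allylic alcohol epoxide | C[C@H]1CC[C@H](O)/C(=C\C[C@@H]4OC4(C)C)[C@@]1(C)CC[C@H]2[C@]3(C)CCC(=O)C(C)(C)O[C@H]3CC[C@]2(C)O | intermediate
26 | sodwanone S | C[C@H]1CC[C@@H]2OC(C)(C)[C@@H](O)CC=C2[C@@]1(C)CC[C@H]1[C@]2(C)CCC(=O)C(C)(C)O[C@H]2CC[C@]1(C)O | target

**Step count and risks**

Total: 16 steps. Longest linear sequence: 15 steps (steps 1–8 and 10–16 from farnesyl acetate); step 9 is a one-step side branch.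

Step 16 is the most likely to fail. The hydroxyl may attack the secondary epoxide carbon C22 (6-exo mode) faster than the tertiary C23 (7-endo mode). The fallback sets out from 25 and comes back at 26. The exo mode is made the intended one: 25 with NaH in THF should close to the dihydropyran carbinol F1. Its tertiary hydroxyl is then ionised with Zn(OAc)2 in aqueous acetic acid with participation of the ring oxygen (oxiranium-ion ring expansion of a tetrahydropyranyl carbinol), and acetate captures C22 to give the ring-enlarged 22-acetate F2 with net retention at C22 (two inversions). K2CO3 in MeOH then gives 26.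

Step 2 is the second. Capture of the C10 cation by the weakly nucleophilic acetate carbonyl may be slow against proton loss, and the acetoxonium ion may hydrolyse without regiocontrol. The fallback sets out from 2 and comes back at 6. Methanolysis (K2CO3, MeOH) gives the diepoxy alcohol F3, and Boc2O with DMAP gives the tert-butyl carbonate F4. The same silyl triflate cascade is then terminated irreversibly by the carbonate with loss of isobutene to give the cyclic carbonate F5. K2CO3 in MeOH gives the 10,12-diol F6, excess TESOTf the bis-silyl ether F7, and selective cleavage of the primary silyl ether (PPTS, MeOH, 0 °C) gives 6.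

Step 10 is the third. Proton transfer from the enolizable β,γ-unsaturated aldehyde to the hindered lithium enolate, or retro-aldol on warming, may compete with C–C bond formation. The fallback sets out from 13 and comes back at 19. The ring enlargement is run as before, but enolate 18 is quenched with TMSCl and the regiodefined trimethylsilyl enol ether F8 is isolated. A Mukaiyama aldol addition with 15 (BF3·OEt2, CH2Cl2, −78 °C) then gives 19 under non-basic conditions.

**Further compounds**

F1 | step 16 | 6-exo product: cyclohexane-fused 3,6-dihydro-2H-pyran with a 2-hydroxypropan-2-yl group at C22 | C[C@H]1CC[C@@H]2O[C@@H](C(C)(C)O)CC=C2[C@@]1(C)CC[C@H]1[C@]2(C)CCC(=O)C(C)(C)O[C@H]2CC[C@]1(C)O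
F2 | step 16 | 22-O-acetyl sodwanone S | C[C@H]1CC[C@@H]2OC(C)(C)[C@@H](OC(C)=O)CC=C2[C@@]1(C)CC[C@H]1[C@]2(C)CCC(=O)C(C)(C)O[C@H]2CC[C@]1(C)O
F3 | step 2 | (6S,7S,10S)-6,7:10,11-diepoxy-(2E)-farnesol | OC/C=C(\C)CC[C@@H]1O[C@@]1(C)CC[C@@H]2OC2(C)C
F4 | step 2 | tert-butyl carbonate of F3 | CC(C)(C)OC(=O)OC/C=C(\C)CC[C@@H]1O[C@@]1(C)CC[C@@H]2OC2(C)C
F5 | step 2 | tricyclic carbonate (1,3-dioxan-2-one bridging O–C10 and O–C12, 3-OTBS) | O=C1OC[C@H]2[C@]3(C)CC[C@H](O[Si](C)(C)C(C)(C)C)C(C)(C)O[C@H]3CC[C@]2(C)O1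
F6 | step 2 | 10,12-diol (3-OTBS) | OC[C@H]1[C@]2(C)CC[C@H](O[Si](C)(C)C(C)(C)C)C(C)(C)O[C@H]2CC[C@]1(C)O
F7 | step 2 | 10,12-bis(triethylsilyl) ether (3-OTBS) | CC[Si](CC)(CC)OC[C@H]1[C@]2(C)CC[C@H](O[Si](C)(C)C(C)(C)C)C(C)(C)O[C@H]2CC[C@]1(C)O[Si](CC)(CC)CC
F8 | step 10 | trimethylsilyl enol ether of the ring-enlarged ketone (C18–OTMS, C18=C19) | C[C@H]1CCC(O[Si](C)(C)C)=C[C@@]1(C)CC[C@H]2[C@]3(C)CC[C@H](O[Si](C)(C)C(C)(C)C)C(C)(C)O[C@H]3CC[C@]2(C)O[Si](CC)(CC)CC
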